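**Retrosynthetic overview**

1. Feature: in the eight-membered ring (C-1 CHOAc, C-2 CH2, C-3 CHMe, C-4/C-5 cyclopropane CH, C-6/C-7 butenolide C=C, C-8 CH side chain) the butenolide alkene carbons C-6 and C-7 are ring neighbours lying opposite the C-1(O)–C-2–C-3(Me) segment. The C-6–C-7 bond is therefore made by a [3,3] shift that opens the C-1–C-4 bond of a cyclobutanol built from C-1 to C-4.
2. Target ⇐ Schenck ene reaction, acetylation and selenoxide dehydrogenation of the saturated cis-lactone alcohol 32 ⇐ (ketone reduction, lactonisation, arm oxidation, cyclopropanation) cyclooct-4-enone 25.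
3. 25 ⇐ anionic oxy-Cope ring expansion of cis-1,2-dialkenylcyclobutanol 22 ⇐ alkenylcerium reagent 21 + cyclobutanone 19.
4. 19 ⇐ asymmetric [2+2] cycloaddition of crotonoyl oxazolidinone 10 with ketene dithioacetal 11; alkenyl iodide 9 ⇐ (R)-citronellal 1 via an ynoate and syn-stannylcupration.
5. Ring order: cyclobutane → eight-membered ring (by ring expansion) → cyclopropane → γ-lactone → butenolide.

Key step: step 14

**Remarks on the chemistry**

- Locants: C-1 to C-8 as in line 1, also for the cyclobutane carbons that become them (carbinol carbon C-1, CH2 C-2, CHMe C-3, arm-bearing carbon C-4). β is the face of the C-3 methyl group, α the opposite face. PMB = 4-methoxybenzyl, TBS = tert-butyldimethylsilyl.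
- Assumption: the (4R,5R)-diol/TiCl2(OiPr)2 catalyst is taken to give (1R,4R)-12; if the first run shows the opposite sense, the (4S,5S)-diol is used with no other change.
- The future lactone carbonyl carbon is carried through steps 11–15 as a PMB-protected allylic alcohol. A carbonyl group on that arm would make the C-4 proton of the cyclobutanone a vinylogous 1,3-dicarbonyl proton (enolisation instead of addition) and would give the alkoxide of step 14 a stabilised leaving group.

**Route**

Step 1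
Reactants: 1 (R)-citronellal
Product: 3 (3R)-3,7-dimethyloct-6-en-1-yne, via enol nonaflate 2 (not isolated)
Conditions: C4F9SO2F, phosphazene base P2-Et, DMF, −20 → 23 °C
Reagents that add atoms: none
Why: One-pot enol nonaflation and base-induced β-elimination converts an enolisable aldehyde into the terminal alkyne of the same carbon count, and the C-3 stereocentre is not acidic under these conditions.

Step 2
Reactants: 3 (3R)-3,7-dimethyloct-6-en-1-yne
Product: 5 methyl (4R)-4,8-dimethylnon-7-en-2-ynoate, via lithium acetylide 4 (not isolated)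
Conditions: nBuLi, THF, −78 °C; ClCO2Me, −78 → 0 °C
Reagents that add atoms: methyl chloroformate, COC(=O)Cl
Why: Acetylide acylation with a chloroformate is a standard ynoate synthesis.

Step 3
Reactants: 5 methyl (4R)-4,8-dimethylnon-7-en-2-ynoate
Product: 6 methyl (2E,4R)-4,8-dimethyl-3-(trimethylstannyl)nona-2,7-dienoate
Conditions: Li[Me3SnCu(SPh)] (from Me6Sn2, MeLi and CuSPh), MeOH, THF, −100 → −78 °C
Reagents that add atoms: lithium (phenylthio)(trimethylstannyl)cuprate Li[Me3SnCu(SPh)], [Li+].C[Sn](C)(C)[Cu-]Sc1ccccc1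
Why: Syn-stannylcupration of the ynoate with immediate low-temperature protonation (kinetic control) places Sn and H cis, so tin ends up trans to the ester, which is the alkene geometry needed for the cis C-6/C-7 relationship later.

Step 4
Reactants: 6 methyl (2E,4R)-4,8-dimethyl-3-(trimethylstannyl)nona-2,7-dienoate
Product: 7 (2E,4R)-4,8-dimethyl-3-(trimethylstannyl)nona-2,7-dien-1-ol
Conditions: iBu2AlH, CH2Cl2, −78 °C; aq. potassium sodium tartrate
Reagents that add atoms: none
Why: 1,2-Reduction of the enoate by the aluminium hydride gives the allylic alcohol without touching the alkenylstannane.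

Step 5
Reactants: 7 (2E,4R)-4,8-dimethyl-3-(trimethylstannyl)nona-2,7-dien-1-ol
Product: 8 tert-butyl{[(2E,4R)-4,8-dimethyl-3-(trimethylstannyl)nona-2,7-dien-1-yl]oxy}dimethylsilane
Conditions: TBSCl, imidazole, CH2Cl2, 23 °C
Reagents that add atoms: tert-butyl(chloro)dimethylsilane, CC(C)(C)[Si](C)(C)Cl
Why: Standard silylation of a primary alcohol gives an ether stable to tBuLi, KH and DDQ.

Step 6
Reactants: 8 tert-butyl{[(2E,4R)-4,8-dimethyl-3-(trimethylstannyl)nona-2,7-dien-1-yl]oxy}dimethylsilane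
Product: 9 tert-butyl{[(2E,4R)-3-iodo-4,8-dimethylnona-2,7-dien-1-yl]oxy}dimethylsilane
Conditions: I2, CH2Cl2, 0 °C
Reagents that add atoms: iodine, II
Why: Iododestannylation proceeds by ipso substitution with retention of alkene geometry and is faster than any reaction of iodine with the trisubstituted alkene.

Step 7
Reactants: 10 3-[(2E)-but-2-enoyl]-1,3-oxazolidin-2-one + 11 1,1-bis(methylsulfanyl)ethene
Product: 12 3-{[(1R,4R)-4-methyl-2,2-bis(methylsulfanyl)cyclobutyl]carbonyl}-1,3-oxazolidin-2-one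
Conditions: TiCl2(OiPr)2 (10–50 mol %), (4R,5R)-2-methyl-2-phenyl-α,α,α′,α′-tetraphenyl-1,3-dioxolane-4,5-dimethanol, 4 Å molecular sieves, toluene–petroleum ether, 0 °C
Reagents that add atoms: none
Why: Titanium-diolate-catalysed asymmetric [2+2] cycloaddition of a ketene dithioacetal to a chelated 3-(2-alkenoyl)oxazolidinone closes the cyclobutane; the (E)-crotonoyl geometry becomes the trans C-3/C-4 relationship and the chiral diolate shields one face of the acceptor, setting both stereocentres.

Step 8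
Reactants: 12 3-{[(1R,4R)-4-methyl-2,2-bis(methylsulfanyl)cyclobutyl]carbonyl}-1,3-oxazolidin-2-one
Product: 13 [(1R,4R)-4-methyl-2,2-bis(methylsulfanyl)cyclobutyl]methanol
Conditions: LiBH4, H2O (1 equiv), Et2O, 0 °C
Reagents that add atoms: none
Why: Borohydride reduction cleaves the N-acyloxazolidinone at the exocyclic carbonyl to the primary alcohol and leaves the thioketal intact.

Step 9
Reactants: 13 [(1R,4R)-4-methyl-2,2-bis(methylsulfanyl)cyclobutyl]methanol
Product: 15 ethyl (2E)-3-[(1R,4R)-4-methyl-2,2-bis(methylsulfanyl)cyclobutyl]prop-2-enoate, via aldehyde 14 (not isolated)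
Conditions: (COCl)2, DMSO, CH2Cl2, −78 °C; Et3N; then Ph3P=CHCO2Et, −78 → 23 °C
Reagents that add atoms: ethyl (triphenylphosphoranylidene)acetate, CCOC(=O)C=P(c1ccccc1)(c1ccccc1)c1ccccc1
Why: Swern oxidation followed by in situ Wittig olefination with a stabilised ylide gives the (E)-enoate, and any epimerisation of the aldehyde α-carbon favours the trans (to methyl) isomer already present.

Step 10
Reactants: 15 ethyl (2E)-3-[(1R,4R)-4-methyl-2,2-bis(methylsulfanyl)cyclobutyl]prop-2-enoate
Product: 16 (2E)-3-[(1R,4R)-4-methyl-2,2-bis(methylsulfanyl)cyclobutyl]prop-2-en-1-ol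
Conditions: iBu2AlH, CH2Cl2, −78 °C; aq. potassium sodium tartrate
Reagents that add atoms: none
Why: 1,2-Reduction of the enoate removes the acidifying ester before the ketone is unmasked.

Step 11
Reactants: 16 (2E)-3-[(1R,4R)-4-methyl-2,2-bis(methylsulfanyl)cyclobutyl]prop-2-en-1-ol
Product: 18 1-methoxy-4-[({(2E)-3-[(1R,4R)-4-methyl-2,2-bis(methylsulfanyl)cyclobutyl]prop-2-en-1-yl}oxy)methyl]benzene, via sodium alkoxide 17 (not isolated)
Conditions: NaH, THF–DMF, 0 °C; 4-MeOC6H4CH2Cl, nBu4NI (cat.), 23 °C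
Reagents that add atoms: 4-methoxybenzyl chloride, COc1ccc(CCl)cc1
Why: Williamson etherification gives a PMB ether that is orthogonal to the TBS ether of the other fragment.

Step 12
Reactants: 18 1-methoxy-4-[({(2E)-3-[(1R,4R)-4-methyl-2,2-bis(methylsulfanyl)cyclobutyl]prop-2-en-1-yl}oxy)methyl]benzene
Product: 19 (2R,3R)-2-{(1E)-3-[(4-methoxybenzyl)oxy]prop-1-en-1-yl}-3-methylcyclobutan-1-one
Conditions: MeI, CaCO3, MeCN–H2O, 45 °C
Reagents that add atoms: water, O
Why: Alkylative hydrolysis of the S,S-dimethyl thioketal under buffered neutral conditions frees the cyclobutanone without moving the β,γ-alkene or disturbing the thermodynamically preferred trans arrangement of arm and methyl.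

Step 13
Reactants: 9 tert-butyl{[(2E,4R)-3-iodo-4,8-dimethylnona-2,7-dien-1-yl]oxy}dimethylsilane + 19 (2R,3R)-2-{(1E)-3-[(4-methoxybenzyl)oxy]prop-1-en-1-yl}-3-methylcyclobutan-1-one
Product: 22 (1S,2R,3R)-1-[(2E,4R)-1-(tert-butyldimethylsilyloxy)-4,8-dimethylnona-2,7-dien-3-yl]-2-{(1E)-3-[(4-methoxybenzyl)oxy]prop-1-en-1-yl}-3-methylcyclobutan-1-ol, via alkenyllithium 20 (not isolated), via alkenylcerium dichloride 21 (not isolated)
Conditions: 9, tBuLi (2 equiv), Et2O, −78 °C; CeCl3, THF, −78 °C; then 19, −78 °C; H2O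
Reagents that add atoms: none
Why: Iodine–lithium exchange with retention, transmetalation to cerium and 1,2-addition (organocerium addition suppresses enolisation of the β,γ-unsaturated ketone) should bring the nucleophile in anti to the C-3 methyl group, which lies across the four-membered ring under the attack trajectory, and hence cis to the flat alkenyl arm, setting C-1; any trans-dialkenyl isomer is removed by chromatography.

Step 14
Reactants: 22 (1S,2R,3R)-1-[(2E,4R)-1-(tert-butyldimethylsilyloxy)-4,8-dimethylnona-2,7-dien-3-yl]-2-{(1E)-3-[(4-methoxybenzyl)oxy]prop-1-en-1-yl}-3-methylcyclobutan-1-ol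
Product: 25 (4Z)-3β-methyl-6β-(PMB-oxymethyl)-7β-(TBS-oxymethyl)-8α-[(2R)-6-methylhept-5-en-2-yl]cyclooct-4-en-1-one, via potassium alkoxide 23 (not isolated), via potassium enolate 24 (not isolated)
Conditions: KH, 18-crown-6, THF, 0 → 23 °C; AcOH, −78 °C; then DBU, CH2Cl2, 23 °C
Reagents that add atoms: none
Why: Deprotonation gives alkoxide 23, whose charge weakens the strained C-1–C-4 bond, and the two cis alkenyl groups fold under the cyclobutane into a boat array in which C-6 and C-7 bond as C-1–C-4 breaks (anionic oxy-Cope [3,3] shift), giving enolate 24. The closest known reaction type is the alkoxide-accelerated rearrangement of cis-1,2-dialkenylcyclobutanols to cyclooct-4-enones. The eight-membered ring is closed by this four-atom sigmatropic ring expansion and not by an end-to-end cyclisation, and the boat geometry fixes the new ring alkene as Z. C-6 and C-7 are set in the transition state: both alkene termini are E, so CH2OPMB and CH2OTBS come out cis, and because both alkenyl groups sit on the cyclobutane face opposite the C-3 methyl group this pair lands on the β-face. C-8 is set afterwards by protonation and base equilibration of the ketone α-centre, which should place the branched side chain trans to the neighbouring CH2OTBS group (α). The step needs the concerted shift to outrun ring cleavage or a 1,3-shift, which the cis arrangement, the absence of an anion-stabilising group on the C-4 arm and the methyl group pointing away from the folding alkenes should secure.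

Step 15
Reactants: 25 (4Z)-3β-methyl-6β-(PMB-oxymethyl)-7β-(TBS-oxymethyl)-8α-[(2R)-6-methylhept-5-en-2-yl]cyclooct-4-en-1-one
Product: 26 3β-methyl-4α,5α-methano-6β-(PMB-oxymethyl)-7β-(TBS-oxymethyl)-8α-[(2R)-6-methylhept-5-en-2-yl]cyclooctan-1-one
Conditions: CH2N2 (excess, slow addition), Pd(OAc)2 (5 mol %), Et2O, 0 °C
Reagents that add atoms: diazomethane, C=[N+]=[N-]
Why: Palladium-catalysed cyclopropanation with diazomethane reacts with the cis-disubstituted ring alkene but not with the trisubstituted side-chain alkene (which a zinc carbenoid would attack first), and attack on the exposed face of the cyclooctene conformer with both allylic substituents pseudo-equatorial puts the new CH2 trans to the C-3 methyl and C-6 arm (α), setting C-4 and C-5.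

Step 16
Reactants: 26 3β-methyl-4α,5α-methano-6β-(PMB-oxymethyl)-7β-(TBS-oxymethyl)-8α-[(2R)-6-methylhept-5-en-2-yl]cyclooctan-1-one
Product: 27 6β-(hydroxymethyl)-3β-methyl-4α,5α-methano-7β-(TBS-oxymethyl)-8α-[(2R)-6-methylhept-5-en-2-yl]cyclooctan-1-one
Conditions: DDQ, CH2Cl2–pH 7 phosphate buffer, 0 °C
Reagents that add atoms: none
Why: Oxidative cleavage of the PMB ether by DDQ frees only the C-6 hydroxymethyl group and leaves the TBS ether, the cyclopropane and the isolated alkene untouched.

Step 17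
Reactants: 27 6β-(hydroxymethyl)-3β-methyl-4α,5α-methano-7β-(TBS-oxymethyl)-8α-[(2R)-6-methylhept-5-en-2-yl]cyclooctan-1-one
Product: 29 3β-methyl-4α,5α-methano-1-oxo-7β-(TBS-oxymethyl)-8α-[(2R)-6-methylhept-5-en-2-yl]cyclooctane-6β-carboxylic acid, via aldehyde 28 (not isolated)
Conditions: TEMPO (20 mol %), PhI(OAc)2 (2.5 equiv), MeCN–H2O, 23 °C
Reagents that add atoms: water, O
Why: Oxoammonium-mediated oxidation of the primary alcohol in wet acetonitrile runs through the aldehyde hydrate to the carboxylic acid and tolerates the ketone, silyl ether and alkene.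

Step 18
Reactants: 29 3β-methyl-4α,5α-methano-1-oxo-7β-(TBS-oxymethyl)-8α-[(2R)-6-methylhept-5-en-2-yl]cyclooctane-6β-carboxylic acid
Product: 31 keto lactone: cis-fused γ-lactone C-6–C(=O)–O–CH2–C-7 (H-6 and H-7 both α) on 3β-methyl-4α,5α-methano-8α-[(2R)-6-methylhept-5-en-2-yl]cyclooctan-1-one, via hydroxy acid 30 (not isolated)
Conditions: HF (48 % aq.), MeCN, 0 → 23 °C
Reagents that add atoms: none
Why: Acidic desilylation frees the C-7 hydroxymethyl group, which lies cis to the C-6 carboxylic acid and closes the five-membered lactone by acid-catalysed lactonisation.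

Step 19
Reactants: 31 keto lactone
Product: 32 1α-hydroxy lactone (1α-ol of 31; hydroxyl cis to the C-8 side chain)
Conditions: LiBH(sBu)3, THF, −78 °C; H2O
Reagents that add atoms: none
Why: The bulky borohydride should attack the C-1 carbonyl from the β-face, anti to the adjacent C-8 side chain (Felkin-type peripheral attack), setting C-1 as the α-alcohol while the lactone is not reduced at −78 °C.

Step 20
Reactants: 32 1α-hydroxy lactone
Product: 34 6α-(phenylselanyl) lactone of 32 (cis ring fusion kept), via dilithium alkoxide enolate 33 (not isolated)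
Conditions: LiN(iPr)2 (2.3 equiv), THF, −78 °C; PhSeSePh, HMPA, −78 → −40 °C; AcOH
Reagents that add atoms: diphenyl diselenide, c1ccc(cc1)[Se][Se]c1ccccc1
Why: Selenenylation of the lactone enolate (the free hydroxyl is carried as its alkoxide, which the diselenide does not attack) should deliver selenium to C-6 on the α-face where the proton was, keeping the cis-fused lactone and placing selenium syn to H-7.

Step 21
Reactants: 34 6α-(phenylselanyl) lactone
Product: 36 butenolide alcohol: 1α-hydroxy-3β-methyl-4α,5α-methano-8α-[(2R)-6-methylhept-5-en-2-yl]cyclooct-6-ene with the but-2-en-4-olide fused at C-6/C-7, via selenoxide 35 (not isolated)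
Conditions: NaIO4, NaHCO3, THF–MeOH–H2O, 0 → 23 °C
Reagents that add atoms: none
Why: Selenoxide syn-elimination takes the syn H-7 and gives the tetrasubstituted butenolide alkene, since elimination toward the cyclopropane would need a strained alkylidenecyclopropane, and periodate avoids the peracid that could epoxidise the side-chain alkene.

Step 22
Reactants: 36 butenolide alcohol
Product: 37 1α-acetate of 36
Conditions: Ac2O, pyridine, DMAP (cat.), CH2Cl2, 23 °C
Reagents that add atoms: acetic anhydride, CC(=O)OC(C)=O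
Why: DMAP-catalysed acylation of the hindered secondary alcohol is placed after the dehydrogenation because an acetate would not survive the amide base of step 20.

Step 23
Reactants: 37 1α-acetate
Product: 38 CNP0205234.1 (target): 1α-acetoxy-3β-methyl-4α,5α-methano-8α-[(2R,4E)-6-hydroperoxy-6-methylhept-4-en-2-yl]cyclooct-6-ene with the but-2-en-4-olide fused at C-6/C-7
Conditions: O2, hν (visible), tetraphenylporphyrin (cat.), CH2Cl2, 0 °C
Reagents that add atoms: dioxygen, O=O
Why: The Schenck ene reaction of singlet oxygen with the electron-rich trisubstituted alkene removes an allylic CH2 hydrogen and gives the tertiary hydroperoxide with the shifted (E)-alkene, while the electron-poor butenolide alkene is inert; the regioisomeric secondary hydroperoxide (hydrogen taken from a methyl group) is expected as well and is separated by chromatography.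

**Compound list**

1 | (R)-citronellal, (3R)-3,7-dimethyloct-6-enal | O=CC[C@H](C)CCC=C(C)C | starting material
2 | (3R)-3,7-dimethylocta-1,6-dien-1-yl nonafluorobutane-1-sulfonate (E/Z mixture) | FC(F)(F)C(F)(F)C(F)(F)C(F)(F)S(=O)(=O)OC=C[C@H](C)CCC=C(C)C | intermediate
3 | (3R)-3,7-dimethyloct-6-en-1-yne | C#C[C@H](C)CCC=C(C)C | intermediate
4 | lithium acetylide of 3 | [Li]C#C[C@H](C)CCC=C(C)C | intermediate
5 | methyl (4R)-4,8-dimethylnon-7-en-2-ynoate | COC(=O)C#C[C@H](C)CCC=C(C)C | intermediate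
6 | methyl (2E,4R)-4,8-dimethyl-3-(trimethylstannyl)nona-2,7-dienoate | COC(=O)/C=C(/[Sn](C)(C)C)[C@H](C)CCC=C(C)C | intermediate
7 | (2E,4R)-4,8-dimethyl-3-(trimethylstannyl)nona-2,7-dien-1-ol | OC/C=C(/[Sn](C)(C)C)[C@H](C)CCC=C(C)C | intermediate
8 | tert-butyl{[(2E,4R)-4,8-dimethyl-3-(trimethylstannyl)nona-2,7-dien-1-yl]oxy}dimethylsilane | CC(C)(C)[Si](C)(C)OC/C=C(/[Sn](C)(C)C)[C@H](C)CCC=C(C)C | intermediate
9 | tert-butyl{[(2E,4R)-3-iodo-4,8-dimethylnona-2,7-dien-1-yl]oxy}dimethylsilane | CC(C)(C)[Si](C)(C)OC/C=C(/I)[C@H](C)CCC=C(C)C | intermediate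
10 | 3-[(2E)-but-2-enoyl]-1,3-oxazolidin-2-one | C/C=C/C(=O)N1CCOC1=O | starting material
11 | 1,1-bis(methylsulfanyl)ethene | C=C(SC)SC | starting material
12 | 3-{[(1R,4R)-4-methyl-2,2-bis(methylsulfanyl)cyclobutyl]carbonyl}-1,3-oxazolidin-2-one | CSC1(SC)C[C@@H](C)[C@@H]1C(=O)N1CCOC1=O | intermediate
13 | [(1R,4R)-4-methyl-2,2-bis(methylsulfanyl)cyclobutyl]methanol | CSC1(SC)C[C@@H](C)[C@@H]1CO | intermediate
14 | (1R,4R)-4-methyl-2,2-bis(methylsulfanyl)cyclobutane-1-carbaldehyde | CSC1(SC)C[C@@H](C)[C@@H]1C=O | intermediate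
15 | ethyl (2E)-3-[(1R,4R)-4-methyl-2,2-bis(methylsulfanyl)cyclobutyl]prop-2-enoate | CSC1(SC)C[C@@H](C)[C@@H]1/C=C/C(=O)OCC | intermediate
16 | (2E)-3-[(1R,4R)-4-methyl-2,2-bis(methylsulfanyl)cyclobutyl]prop-2-en-1-ol | CSC1(SC)C[C@@H](C)[C@@H]1/C=C/CO | intermediate
17 | sodium alkoxide of 16 | CSC1(SC)C[C@@H](C)[C@@H]1/C=C/C[O-].[Na+] | intermediate
18 | 1-methoxy-4-[({(2E)-3-[(1R,4R)-4-methyl-2,2-bis(methylsulfanyl)cyclobutyl]prop-2-en-1-yl}oxy)methyl]benzene | CSC1(SC)C[C@@H](C)[C@@H]1/C=C/COCc1ccc(OC)cc1 | intermediate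
19 | (2R,3R)-2-{(1E)-3-[(4-methoxybenzyl)oxy]prop-1-en-1-yl}-3-methylcyclobutan-1-one | O=C1C[C@@H](C)[C@@H]1/C=C/COCc1ccc(OC)cc1 | intermediate
20 | alkenyllithium from 9 (Li in place of I, geometry retained) | [Li]/C(=C/CO[Si](C)(C)C(C)(C)C)[C@H](C)CCC=C(C)C | intermediate
21 | alkenylcerium dichloride from 20 | Cl[Ce](Cl)/C(=C/CO[Si](C)(C)C(C)(C)C)[C@H](C)CCC=C(C)C | intermediate
22 | (1S,2R,3R)-1-[(2E,4R)-1-(tert-butyldimethylsilyloxy)-4,8-dimethylnona-2,7-dien-3-yl]-2-{(1E)-3-[(4-methoxybenzyl)oxy]prop-1-en-1-yl}-3-methylcyclobutan-1-ol (alkenyl groups cis, methyl trans to both) | O[C@@]1(/C(=C/CO[Si](C)(C)C(C)(C)C)[C@H](C)CCC=C(C)C)C[C@@H](C)[C@@H]1/C=C/COCc1ccc(OC)cc1 | intermediate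
23 | potassium alkoxide of 22 | [K+].[O-][C@@]1(/C(=C/CO[Si](C)(C)C(C)(C)C)[C@H](C)CCC=C(C)C)C[C@@H](C)[C@@H]1/C=C/COCc1ccc(OC)cc1 | intermediate
24 | potassium C-1/C-8 enolate of 25 | [K+].[O-]/C1=C(\[C@H](C)CCC=C(C)C)[C@H](CO[Si](C)(C)C(C)(C)C)[C@H](COCc2ccc(OC)cc2)/C=C\[C@H](C)C1 | intermediate
25 | (4Z)-3β-methyl-6β-(PMB-oxymethyl)-7β-(TBS-oxymethyl)-8α-[(2R)-6-methylhept-5-en-2-yl]cyclooct-4-en-1-one | O=C1C[C@@H](C)/C=C\[C@@H](COCc2ccc(OC)cc2)[C@@H](CO[Si](C)(C)C(C)(C)C)[C@@H]1[C@H](C)CCC=C(C)C | intermediate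
26 | 3β-methyl-4α,5α-methano-6β-(PMB-oxymethyl)-7β-(TBS-oxymethyl)-8α-[(2R)-6-methylhept-5-en-2-yl]cyclooctan-1-one | O=C1C[C@@H](C)[C@@H]2C[C@@H]2[C@@H](COCc2ccc(OC)cc2)[C@@H](CO[Si](C)(C)C(C)(C)C)[C@@H]1[C@H](C)CCC=C(C)C | intermediate
27 | 6β-(hydroxymethyl) compound from 26 | O=C1C[C@@H](C)[C@@H]2C[C@@H]2[C@@H](CO)[C@@H](CO[Si](C)(C)C(C)(C)C)[C@@H]1[C@H](C)CCC=C(C)C | intermediate
28 | 6β-carbaldehyde from 27 | O=C1C[C@@H](C)[C@@H]2C[C@@H]2[C@@H](C=O)[C@@H](CO[Si](C)(C)C(C)(C)C)[C@@H]1[C@H](C)CCC=C(C)C | intermediate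
29 | 6β-carboxylic acid | O=C1C[C@@H](C)[C@@H]2C[C@@H]2[C@@H](C(=O)O)[C@@H](CO[Si](C)(C)C(C)(C)C)[C@@H]1[C@H](C)CCC=C(C)C | intermediate
30 | 7β-(hydroxymethyl) 6β-carboxylic acid | O=C1C[C@@H](C)[C@@H]2C[C@@H]2[C@@H](C(=O)O)[C@@H](CO)[C@@H]1[C@H](C)CCC=C(C)C | intermediate
31 | keto lactone (cis-fused γ-lactone, H-6 and H-7 α) | O=C1C[C@@H](C)[C@@H]2C[C@@H]2[C@@H]2[C@@H](COC2=O)[C@@H]1[C@H](C)CCC=C(C)C | intermediate
32 | 1α-hydroxy lactone | O[C@@H]1C[C@@H](C)[C@@H]2C[C@@H]2[C@@H]2[C@@H](COC2=O)[C@@H]1[C@H](C)CCC=C(C)C | intermediate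
33 | dilithium alkoxide/lactone enolate of 32 | [Li+].[Li+].[O-][C@@H]1C[C@@H](C)[C@@H]2C[C@@H]2C2=C([O-])OC[C@H]2[C@@H]1[C@H](C)CCC=C(C)C | intermediate
34 | 6α-(phenylselanyl) lactone | O[C@@H]1C[C@@H](C)[C@@H]2C[C@@H]2[C@]2([Se]c3ccccc3)[C@@H](COC2=O)[C@@H]1[C@H](C)CCC=C(C)C | intermediate
35 | selenoxide of 34 | O[C@@H]1C[C@@H](C)[C@@H]2C[C@@H]2[C@]2([Se](=O)c3ccccc3)[C@@H](COC2=O)[C@@H]1[C@H](C)CCC=C(C)C | intermediate
36 | butenolide alcohol | O[C@@H]1C[C@@H](C)[C@@H]2C[C@@H]2C2=C(COC2=O)[C@@H]1[C@H](C)CCC=C(C)C | intermediate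
37 | butenolide acetate | CC(=O)O[C@@H]1C[C@@H](C)[C@@H]2C[C@@H]2C2=C(COC2=O)[C@@H]1[C@H](C)CCC=C(C)C | intermediate
38 | CNP0205234.1 | CC(=O)O[C@@H]1C[C@@H](C)[C@@H]2C[C@@H]2C2=C(COC2=O)[C@@H]1[C@H](C)C/C=C/C(C)(C)OO | target

**Step count and risks**

Total steps: 23. Longest linear sequence: 17 steps (steps 1–6 or 7–12, then 13–23).

Steps most likely to fail:

1. Step 13. What may go wrong: the alkenylcerium reagent may enter anti to the alkenyl arm on the neighbouring carbon instead of anti to the C-3 methyl group (poor or reversed facial selectivity), giving the trans-dialkenyl carbinol that cannot reach the boat array; enolisation may also return ketone. Fallback (sets out from 13, comes back at 22): the arm is carried through the addition as a slim alkyne, so that only the C-3 methyl group differentiates the two faces. Alcohol 13 is oxidised as in step 9, and aldehyde 14 is treated with the Ohira–Bestmann reagent (K2CO3, MeOH) to give the terminal alkyne (1R,4R)-1-ethynyl-4-methyl-2,2-bis(methylsulfanyl)cyclobutane F1. Lithiation (nBuLi) and paraformaldehyde give the propargylic alcohol F2, which is protected (NaH, 4-methoxybenzyl chloride) as the PMB ether F3 and unmasked (MeI, CaCO3, aqueous MeCN) to the alkynyl ketone F4. Addition of alkenylcerium 21 gives the alkynyl carbinol F5. Ruthenium-catalysed trans-hydrosilylation ([Cp*Ru(MeCN)3]PF6, (EtO)3SiH) gives the (Z)-vinylsilane F6, and protodesilylation (AgF, aqueous THF–MeOH) leaves the (E)-alkene of 22.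

2. Step 14. What may go wrong: heterolytic cleavage of the C-1–C-4 bond of the alkoxide or a 1,3-shift may compete with the concerted shift, and protonation at C-8 may occur from the wrong face and not equilibrate. Fallback (from 22, back at 25): a charge-neutral silyloxy-Cope rearrangement. Carbinol 22 is silylated with N-(trimethylsilyl)imidazole to the trimethylsilyl ether F7, which is heated in toluene (80–110 °C) so that the thermal [3,3] shift of the cis-1,2-dialkenylcyclobutane gives the trimethylsilyl enol ether F8. Mild hydrolysis (aqueous citric acid, THF) followed by the same DBU equilibration gives 25.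

3. Step 15. What may go wrong: carbene transfer to a ring alkene flanked by two allylic branches may be slow (incomplete conversion, catalyst decomposition) or take the wrong face. Fallback (from 25, back at 26): hydroxyl-directed zinc carbenoid delivery. Ketone 25 is reduced (LiBH(sBu)3, THF, −78 °C) to the 1α-alcohol F9. Its zinc alkoxide (Et2Zn, CH2I2, CH2Cl2, −20 °C, about one equivalent of carbenoid) should deliver CH2 across the ring to the α-face of the C-4=C-5 alkene faster than the remote side-chain alkene reacts, giving the cyclopropyl alcohol F10. Oxidation with Dess–Martin periodinane returns ketone 26.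

**Further compounds**

F1 | step 13 | (1R,4R)-1-ethynyl-4-methyl-2,2-bis(methylsulfanyl)cyclobutane | CSC1(SC)C[C@@H](C)[C@@H]1C#C
F2 | step 13 | 3-[(1R,4R)-4-methyl-2,2-bis(methylsulfanyl)cyclobutyl]prop-2-yn-1-ol | CSC1(SC)C[C@@H](C)[C@@H]1C#CCO
F3 | step 13 | PMB ether of F2 | CSC1(SC)C[C@@H](C)[C@@H]1C#CCOCc1ccc(OC)cc1
F4 | step 13 | (2R,3R)-2-{3-[(4-methoxybenzyl)oxy]prop-1-yn-1-yl}-3-methylcyclobutan-1-one | O=C1C[C@@H](C)[C@@H]1C#CCOCc1ccc(OC)cc1
F5 | step 13 | alkynyl carbinol (alkyne analogue of 22) | O[C@@]1(/C(=C/CO[Si](C)(C)C(C)(C)C)[C@H](C)CCC=C(C)C)C[C@@H](C)[C@@H]1C#CCOCc1ccc(OC)cc1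
F6 | step 13 | (Z)-triethoxysilyl alkene from F5 (one regioisomer shown) | O[C@@]1(/C(=C/CO[Si](C)(C)C(C)(C)C)[C@H](C)CCC=C(C)C)C[C@@H](C)[C@@H]1/C(=C/COCc1ccc(OC)cc1)[Si](OCC)(OCC)OCC
F7 | step 14 | trimethylsilyl ether of 22 | C[Si](C)(C)O[C@@]1(/C(=C/CO[Si](C)(C)C(C)(C)C)[C@H](C)CCC=C(C)C)C[C@@H](C)[C@@H]1/C=C/COCc1ccc(OC)cc1
F8 | step 14 | trimethylsilyl enol ether of 25 | C[Si](C)(C)O/C1=C(\[C@H](C)CCC=C(C)C)[C@H](CO[Si](C)(C)C(C)(C)C)[C@H](COCc2ccc(OC)cc2)/C=C\[C@H](C)C1
F9 | step 15 | 1α-alcohol of 25 | O[C@@H]1C[C@@H](C)/C=C\[C@@H](COCc2ccc(OC)cc2)[C@@H](CO[Si](C)(C)C(C)(C)C)[C@@H]1[C@H](C)CCC=C(C)C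
F10 | step 15 | 1α-alcohol of 26 | O[C@@H]1C[C@@H](C)[C@@H]2C[C@@H]2[C@@H](COCc2ccc(OC)cc2)[C@@H](CO[Si](C)(C)C(C)(C)C)[C@@H]1[C@H](C)CCC=C(C)C
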